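## Analysis of the target

Target 31 is a labdane diester built on a trans-fused decalin (ring A = C1–C5 and C10, ring B = C5–C10, labdane numbering). C9 carries the chain C11–C15 with an E-configured C13=C14 alkene, the C16 methyl and the C15 acetate. There are three contiguous stereocentres, two of them quaternary: C4 (C18 methyl equatorial, C19 methyl ester axial), C5 (H anti to C20) and C10 (C20 methyl axial). The ester and C20 sit 1,3-diaxial on the same face; the absolute configuration is 4S,5R,10S. The C8=C9 alkene is tetrasubstituted (C17 methyl on C8, chain on C9) and lies next to quaternary C10. Sensitive groups are the allylic acetate (ionised by zerovalent palladium, cleaved by amide bases), the acid-isomerisable alkenes and, in intermediates, a 2-substituted acrylate. The difficulties are the 1,3-related quaternary centres with the larger group axial, the C9–C11 bond at a hindered, fully substituted sp2 carbon with the alkene fixed between C8 and C9, and the E geometry at C13. The strategy rests on ring B: C9 (oxygenated), C8 with its methyl, C7, C6, and the C5 stereocentre with a three-carbon branch map atom for atom onto (R)-carvone 1. Its isopropenyl group supplies C4, C3 and C19, so ring A needs only the two-carbon bridge C1–C2 from C10 to the isopropenyl terminus.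

## Retrosynthetic reasoning

**C15–O.** The acetate of 31 is removed first, to alcohol 30 and then to silyl ether 29. An allylic acetate would survive neither the amide base needed at C4 nor zerovalent palladium at C9, so the C15 oxygen travels as a robust silyl ether.

**C4–C18.** Cutting the C18 methyl from 29 gives ester 27 and iodomethane 2. The forward step is an ester enolate methylation in which the axial C10 methyl blocks one face. Placing it late means that whatever configuration C4 takes in the ring closure is erased.

**C9–C11.** This sp2–sp3 bond is cut to alkenyl triflate 17 and zinc reagent 26 (from iodide 25). The whole side chain arrives in one convergent step, and the alkene position is already fixed in the triflate, so no isomerisation-prone dehydration is needed.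

**Triflate to enone.** Triflate 17 is the trapped C8–C9 enolate of a C9 ketone. Generating it by 1,4-reduction of enone 15 leaves no regiochemical choice. This is why the C9 carbonyl and the C8 methyl must survive ring closure as an enone.

**C2–C3 (key disconnection).** Opening ring A of 15 at C2–C3 gives acid 14. The acid has a methyl acrylate unit on C5 and a propanoic acid arm on C10. The cut falls between two CH2 groups, so no stereocentre is made at the new bond. The trans fusion is stored beforehand in C5 and C10. Decarboxylation gives a C2 radical that must add to the acrylate terminus C3 rather than to the ring enone.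

**Adjusting the two arms.** Acid 14 goes back through alcohol 13, acid 12, aldehyde 11, chloro alcohol 10 and allyl chloride 8 to dialkylated carvone 7. No skeletal bond is cut. The isopropenyl methyl is raised to the ester level and the allyl terminus to the acid level. The order is chosen so that each reagent meets only compatible groups and the free acid appears only in 14.

**C10–C1 and C10–C20.** Compound 7 comes from 1 by two enolate alkylations, first with 2 (to 4) and then with allyl bromide 5. The second electrophile enters anti to the C5 substituent, so this order sets C10 correctly. An acrylate ester would give the acid level directly. Its adduct enolate, however, is held over C7 of the ring enone and would close a bicyclo[2.2.2]octanone by a second conjugate addition. The allyl group cannot do this.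

**Side chain.** Iodide 25 goes back through alcohol 24, bis-silyl ether 23 and allylic alcohol 22 to alkyne 19 and but-3-yn-1-ol 18. The C13–C16 and C14–C15 bonds are cut. A syn methyl–aluminium addition across the alkyne followed by one-carbon trapping fixes the E geometry.

## Alternatives that were turned down

**Alternative 1: intramolecular Diels–Alder through the tetrasubstituted alkene.**
- Disconnection: C1–C2 and C5–C10, opening both rings of bicyclic diene ester A1 to acyclic tetraene ester A2. In A2 the C8=C9 alkene is the tether and the side chain is already attached.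
- Forward step: a chiral oxazaborolidinium Lewis acid activates the ester-bearing diene C2–C5, which adds to the isopropenyl alkene C10=C1.
- For: two rings and both C5 and C10 in one step; no hindered coupling at C9; on bond-forming economy it is stronger than the chosen route.
- Against: the Lewis acid binds the diene, not the dienophile. The dienophile is an unactivated 1,1-disubstituted alkene that is itself part of the diene C8=C9–C10=C1, so reversed pairings and dimerisation of the 2-alkoxycarbonyl diene compete. Enantiofacial control would come from a catalyst remote from C10, with no stereocentre in the substrate. A2 also needs a stereodefined acyclic tetrasubstituted alkene, which is as hard as the problem it replaces.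
- Comparison: the chosen route takes absolute configuration from 1, gets the tetrasubstituted alkene regiospecifically from a ring enone, and uses only precedented reaction types.

**Alternative 2: ring-closing enyne metathesis for ring B.**
- Disconnection: the C8=C9 bond of vinyl diene A3, back to ring A enyne A4 (ethynyl on C10, 3-methylbut-3-enyl arm on C5).
- Forward step: the second-generation Grubbs catalyst RuCl2(CHPh)(H2IMes)(PCy3) closes ring B and leaves a C11=C12 vinyl group.
- For: the tetrasubstituted alkene and the C9–C11 bond form together. The vinyl group allows hydroboration and an unhindered sp3–sp2 coupling; for attaching the side chain this is stronger than the hindered coupling of 17.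
- Against: closing a tetrasubstituted ring alkene from a 1,1-disubstituted alkene and an alkyne on a quaternary carbon is among the slowest metathesis classes. A4 must already hold the C5/C10 relationship, including a quaternary propargylic centre with no cheap source. The conjugated ring A ester must later be reduced and methylated beside a 1,3-diene.
- Comparison: the chosen route buys ring B intact, sets C10 by substrate-controlled alkylation, and accepts a harder coupling at C9 in exchange.

**Alternative 3: quinone Diels–Alder for ring A.**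
- Disconnection: C1–C10 and C4–C5 of enedione A5, back to 2,6-dimethyl-1,4-benzoquinone A6 and methyl (2E)-penta-2,4-dienoate A7.
- Forward step: cycloaddition under a chiral oxazaborolidinium Lewis acid, then epimerisation at C5 with amine base to the trans fusion.
- For: two achiral commercial components and one catalytic step give a decalin with quaternary C10 and the same C9 ketone/C8 methyl enone as 15. In step count to the bicycle it is clearly stronger than the nine steps to 15.
- Against: both partners are electron-poor, so reactivity and regiochemistry lie outside the usual donor-diene rules. The trans fusion depends on an equilibrium at C5, which for angularly methylated decalindiones does not clearly favour trans. A5 carries a C6 carbonyl and a C2=C3 alkene that 31 lacks, and removing them beside the C9 enone costs several chemoselective steps.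
- Comparison: the chosen route gives the exact oxidation pattern and a trans fusion fixed by stereocentres before ring closure.

Key step: step 9

Assumption: protonation at C4 in step 9 should give both C4 epimers. Compounds 15, 16, 17 and 27 are written as the equatorial ester (1R); the epimer is carried along because both give the same enolate 28 in step 17.

## Route

**Step 1**
Reactants: 1 (R)-(−)-carvone; 2 iodomethane
Product: 4 (5R)-2,6-dimethyl-5-(prop-1-en-2-yl)cyclohex-2-en-1-one (both C6 epimers), via lithium dienolate of carvone 3 (not isolated)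
Conditions: LiN(iPr)2, THF, −78 °C; MeI, −78 → 0 °C
Reagents that add atoms: iodomethane (2), CI
Why: Kinetic deprotonation at the α′-CH2 gives the cross-conjugated dienolate, which is C-methylated (enolate alkylation). The new centre forms as an epimer mixture that step 2 erases.

**Step 2**
Reactants: 4 (5R)-2,6-dimethyl-5-(prop-1-en-2-yl)cyclohex-2-en-1-one; 5 allyl bromide
Product: 7 (5S,6S)-2,6-dimethyl-5-(prop-1-en-2-yl)-6-(prop-2-en-1-yl)cyclohex-2-en-1-one, via lithium dienolate of 6-methylcarvone 6 (not isolated)
Conditions: LiN(iPr)2, THF, −78 → −20 °C; allyl bromide, −78 °C → rt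
Reagents that add atoms: allyl bromide (5), C=CCBr
Why: Enolate alkylation at the only remaining α′-H. The electrophile approaches anti to the C5 isopropenyl group, so the quaternary centre (C10 of the target) should carry the methyl cis and the three-carbon arm trans to it. Allyl bromide is used because an acrylate adduct would cyclise onto the enone.

**Step 3**
Reactants: 7 (5S,6S)-2,6-dimethyl-5-(prop-1-en-2-yl)-6-(prop-2-en-1-yl)cyclohex-2-en-1-one
Product: 8 (5R,6S)-5-(3-chloroprop-1-en-2-yl)-2,6-dimethyl-6-(prop-2-en-1-yl)cyclohex-2-en-1-one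
Conditions: Ca(OCl)2, CO2 (solid), CH2Cl2/H2O, 0 °C
Reagents that add atoms: calcium hypochlorite Ca(OCl)2, [Ca+2].[O-]Cl.[O-]Cl
Why: Ene-type allylic chlorination by hypochlorous acid. Chlorine adds to the terminal CH2 of the electron-rich 1,1-disubstituted alkene and a methyl proton is lost. The monosubstituted allyl group and the electron-poor enone alkene react far more slowly.

**Step 4**
Reactants: 8 (5R,6S)-5-(3-chloroprop-1-en-2-yl)-2,6-dimethyl-6-(prop-2-en-1-yl)cyclohex-2-en-1-one
Product: 10 (5R,6S)-5-(3-chloroprop-1-en-2-yl)-6-(3-hydroxypropyl)-2,6-dimethylcyclohex-2-en-1-one, via B-alkyldicyclohexylborane 9 (not isolated)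
Conditions: Cy2BH (from BH3·SMe2 and cyclohexene), THF, 0 °C; NaBO3·4H2O, THF/H2O, rt
Reagents that add atoms: sodium perborate NaBO3·4H2O, [Na+].[O-]OB=O
Why: Anti-Markovnikov hydroboration–oxidation. The bulky dialkylborane should take the unhindered monosubstituted alkene well before the 1,1-disubstituted alkene (deactivated by its allylic chlorine) or the hindered conjugated ketone. Perborate oxidises the C–B bond without strong base, sparing enone and chloride.

**Step 5**
Reactants: 10 (5R,6S)-5-(3-chloroprop-1-en-2-yl)-6-(3-hydroxypropyl)-2,6-dimethylcyclohex-2-en-1-one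
Product: 11 2-[(1S,2S)-2-(3-hydroxypropyl)-2,4-dimethyl-3-oxocyclohex-4-en-1-yl]prop-2-enal
Conditions: Me3NO (anhydrous), NaI (cat.), DMSO, rt
Reagents that add atoms: trimethylamine N-oxide, C[N+](C)(C)[O-]
Why: Kornblum-type oxidation with an amine N-oxide: O-alkylation by the allylic chloride, then elimination of the amine. SN2 and SN2′ attack give the same product in this symmetric allyl system, and the primary alcohol is not oxidised.

**Step 6**
Reactants: 11 2-[(1S,2S)-2-(3-hydroxypropyl)-2,4-dimethyl-3-oxocyclohex-4-en-1-yl]prop-2-enal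
Product: 12 2-[(1R,2S)-2-(3-hydroxypropyl)-2,4-dimethyl-3-oxocyclohex-4-en-1-yl]prop-2-enoic acid
Conditions: NaClO2, NaH2PO4, 2-methylbut-2-ene, t-BuOH/H2O, 0 °C → rt
Reagents that add atoms: sodium chlorite NaClO2, [Na+].[O-]Cl=O
Why: Pinnick oxidation converts the α-methylene aldehyde to the acid without touching the enone, the alkene or the primary alcohol; the alkene additive scavenges the hypochlorite by-product.

**Step 7**
Reactants: 12 2-[(1R,2S)-2-(3-hydroxypropyl)-2,4-dimethyl-3-oxocyclohex-4-en-1-yl]prop-2-enoic acid; 2 iodomethane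
Product: 13 methyl 2-[(1R,2S)-2-(3-hydroxypropyl)-2,4-dimethyl-3-oxocyclohex-4-en-1-yl]prop-2-enoate
Conditions: MeI, KHCO3, DMF, rt
Reagents that add atoms: iodomethane (2), CI
Why: SN2 O-alkylation of the carboxylate under weak base. The alcohol is not alkylated and the acrylate meets no strong nucleophile.

**Step 8**
Reactants: 13 methyl 2-[(1R,2S)-2-(3-hydroxypropyl)-2,4-dimethyl-3-oxocyclohex-4-en-1-yl]prop-2-enoate
Product: 14 3-[(1S,6R)-6-(3-methoxy-3-oxoprop-1-en-2-yl)-1,3-dimethyl-2-oxocyclohex-3-en-1-yl]propanoic acid
Conditions: CrO3, H2SO4, H2O, acetone, 0 °C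
Reagents that add atoms: chromium trioxide CrO3, O=[Cr](=O)=O; water, O
Why: Jones oxidation takes the primary alcohol through the aldehyde hydrate to the acid; acrylate and enone are inert to chromic acid. Any C9 carbinol formed by over-reduction in step 4 would be returned to the ketone here.

**Step 9 (key step)**
Reactants: 14 3-[(1S,6R)-6-(3-methoxy-3-oxoprop-1-en-2-yl)-1,3-dimethyl-2-oxocyclohex-3-en-1-yl]propanoic acid
Product: 15 methyl (1R,4aS,8aS)-4a,6-dimethyl-5-oxo-1,2,3,4,4a,5,8,8a-octahydronaphthalene-1-carboxylate
Conditions: Ir[dF(CF3)ppy]2(dtbbpy)PF6 (1 mol %), K2HPO4, DMF (0.01 M), blue LEDs (450 nm), rt, degassed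
Reagents that add atoms: none
Why: The excited trivalent iridium complex oxidises the carboxylate of 14 by single-electron transfer; loss of CO2 gives the primary C2 radical, which adds to the unsubstituted terminus C3 of the acrylate, and the ester-stabilised C4 radical is reduced by the divalent iridium complex to the enolate and protonated, so the step is redox-neutral. The closest known reaction type is the photoredox decarboxylative Giese addition of aliphatic acids to acrylates, combined with the 6-endo cyclisation of hex-5-enyl radicals bearing an ester on the inner alkene carbon. Ring A closes in the 6-endo-trig mode through a chair-like transition state with both arms pseudo-equatorial on ring B. The trans fusion follows by construction, because C5 and C10 are already stereocentres with the arms trans. The only new stereocentre, C4, is set by enolate protonation and needs no control, since step 17 makes it planar again. 6-endo over 5-exo closure is secured by the ester on C4: attack there is hindered and would give an unstabilised primary radical in a strained trans-hydrindanone, whereas attack at C3 is polarity-matched and gives a tertiary α-ester radical. Selectivity for the acrylate over the ring enone rests on the unsubstituted acceptor terminus and on geometry, because C7 is substituted and is reached only from the diaxial conformer through a boat leading to a bicyclo[2.2.2]octanone. High dilution suppresses intermolecular addition.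

**Step 10**
Reactants: 15 methyl (1R,4aS,8aS)-4a,6-dimethyl-5-oxo-1,2,3,4,4a,5,8,8a-octahydronaphthalene-1-carboxylate
Product: 17 methyl (1R,4aS,8aS)-4a,6-dimethyl-5-{[(trifluoromethyl)sulfonyl]oxy}-1,2,3,4,4a,7,8,8a-octahydronaphthalene-1-carboxylate, via lithium C8–C9 enolate 16 (not isolated)
Conditions: Li[HB(sec-Bu)3], THF, −78 °C; PhNTf2, −78 °C → rt
Reagents that add atoms: N-phenylbis(trifluoromethanesulfonimide), O=S(=O)(N(c1ccccc1)S(=O)(=O)C(F)(F)F)C(F)(F)F
Why: Conjugate hydride addition: the carbonyl is shielded by quaternary C10 and C7 bears no extra substituent, so the bulky borohydride should add 1,4 and give the C8–C9 enolate regiospecifically. O-sulfonylation then gives the enol triflate; the ester is not reduced at −78 °C.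

**Step 11**
Reactants: 18 but-3-yn-1-ol
Product: 19 tert-butyl(but-3-yn-1-yloxy)dimethylsilane
Conditions: TBSCl, imidazole, CH2Cl2, rt
Reagents that add atoms: tert-butyl(chloro)dimethylsilane, CC(C)(C)[Si](C)(C)Cl
Why: Standard silylation of a primary alcohol; this acid-labile group will later be removed selectively.

**Step 12**
Reactants: 19 tert-butyl(but-3-yn-1-yloxy)dimethylsilane
Product: 22 (2E)-5-{[tert-butyl(dimethyl)silyl]oxy}-3-methylpent-2-en-1-ol, via alkenyldimethylalane 20 (not isolated), via lithium alkenylaluminate 21 (not isolated)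
Conditions: AlMe3, Cp2ZrCl2 (cat.), CH2Cl2, 0 °C → rt; n-BuLi, THF/hexane, −78 → 0 °C; (CH2O)n, rt
Reagents that add atoms: trimethylaluminium AlMe3, C[Al](C)C; paraformaldehyde (CH2O)n, as formaldehyde C=O
Why: Negishi zirconium-catalysed carboalumination adds methyl and aluminium syn across the alkyne, with aluminium on the terminal carbon. Hydroxymethylation of the aluminate occurs with retention, so the E alkene (C12 trans to C15) is fixed.

**Step 13**
Reactants: 22 (2E)-5-{[tert-butyl(dimethyl)silyl]oxy}-3-methylpent-2-en-1-ol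
Product: 23 tert-butyl{[(2E)-5-{[tert-butyl(dimethyl)silyl]oxy}-3-methylpent-2-en-1-yl]oxy}diphenylsilane
Conditions: TBDPSCl, imidazole, CH2Cl2, rt
Reagents that add atoms: tert-butyl(chloro)diphenylsilane, CC(C)(C)[Si](Cl)(c1ccccc1)c1ccccc1
Why: Silylation of the allylic alcohol with the more acid-stable group, which withstands the organozinc, zerovalent palladium and the amide base used later.

**Step 14**
Reactants: 23 tert-butyl{[(2E)-5-{[tert-butyl(dimethyl)silyl]oxy}-3-methylpent-2-en-1-yl]oxy}diphenylsilane
Product: 24 (3E)-5-{[tert-butyl(diphenyl)silyl]oxy}-3-methylpent-3-en-1-ol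
Conditions: camphor-10-sulfonic acid (cat.), MeOH/CH2Cl2, 0 °C
Reagents that add atoms: none
Why: Acid-catalysed methanolysis removes the primary tert-butyldimethylsilyl ether much faster than the tert-butyldiphenylsilyl ether.

**Step 15**
Reactants: 24 (3E)-5-{[tert-butyl(diphenyl)silyl]oxy}-3-methylpent-3-en-1-ol
Product: 25 tert-butyl{[(2E)-5-iodo-3-methylpent-2-en-1-yl]oxy}diphenylsilane
Conditions: I2, PPh3, imidazole, CH2Cl2, 0 °C → rt
Reagents that add atoms: iodine, II
Why: Appel-type iodination: the alkoxyphosphonium salt is displaced by iodide in an SN2 reaction at the unhindered primary carbon, without touching the alkene.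

**Step 16**
Reactants: 25 tert-butyl{[(2E)-5-iodo-3-methylpent-2-en-1-yl]oxy}diphenylsilane; 17 methyl (1R,4aS,8aS)-4a,6-dimethyl-5-{[(trifluoromethyl)sulfonyl]oxy}-1,2,3,4,4a,7,8,8a-octahydronaphthalene-1-carboxylate
Product: 27 methyl (1R,4aS,8aS)-5-[(3E)-5-{[tert-butyl(diphenyl)silyl]oxy}-3-methylpent-3-en-1-yl]-4a,6-dimethyl-1,2,3,4,4a,7,8,8a-octahydronaphthalene-1-carboxylate, via homoallylic zinc iodide 26 (not isolated)
Conditions: Zn, LiCl, THF, 40 °C; then 17, Pd(OAc)2 (cat.), 2-dicyclohexylphosphino-2′,6′-dimethoxybiphenyl (cat.), THF/NMP, 50 °C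
Reagents that add atoms: none
Why: Negishi coupling: zinc inserts into the primary iodide, zerovalent palladium adds to the alkenyl triflate, and transmetalation and reductive elimination form C9–C11. The bulky electron-rich phosphine should favour reductive elimination over β-hydride elimination; no stereocentre or alkene geometry is involved.

**Step 17**
Reactants: 27 methyl (1R,4aS,8aS)-5-[(3E)-5-{[tert-butyl(diphenyl)silyl]oxy}-3-methylpent-3-en-1-yl]-4a,6-dimethyl-1,2,3,4,4a,7,8,8a-octahydronaphthalene-1-carboxylate; 2 iodomethane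
Product: 29 methyl (1S,4aS,8aR)-5-[(3E)-5-{[tert-butyl(diphenyl)silyl]oxy}-3-methylpent-3-en-1-yl]-1,4a,6-trimethyl-1,2,3,4,4a,7,8,8a-octahydronaphthalene-1-carboxylate, via lithium ester enolate 28 (not isolated)
Conditions: LiN(iPr)2, THF, −78 °C; MeI, DMPU, −78 → 0 °C
Reagents that add atoms: iodomethane (2), CI
Why: Ester enolate alkylation. The β face of the exocyclic enolate is blocked by the axial C10 methyl, so iodomethane should enter equatorially from the α face, leaving C18 equatorial and the ester axial, syn to C20. Both C4 epimers of 27 converge on 28.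

**Step 18**
Reactants: 29 methyl (1S,4aS,8aR)-5-[(3E)-5-{[tert-butyl(diphenyl)silyl]oxy}-3-methylpent-3-en-1-yl]-1,4a,6-trimethyl-1,2,3,4,4a,7,8,8a-octahydronaphthalene-1-carboxylate
Product: 30 methyl (1S,4aS,8aR)-5-[(3E)-5-hydroxy-3-methylpent-3-en-1-yl]-1,4a,6-trimethyl-1,2,3,4,4a,7,8,8a-octahydronaphthalene-1-carboxylate
Conditions: (n-Bu)4NF, THF, 0 °C → rt
Reagents that add atoms: none
Why: Fluoride cleaves the silyl ether; the hindered axial methyl ester and both alkenes are unaffected.

**Step 19**
Reactants: 30 methyl (1S,4aS,8aR)-5-[(3E)-5-hydroxy-3-methylpent-3-en-1-yl]-1,4a,6-trimethyl-1,2,3,4,4a,7,8,8a-octahydronaphthalene-1-carboxylate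
Product: 31 methyl (1S,4aS,8aR)-5-[(3E)-5-(acetyloxy)-3-methylpent-3-en-1-yl]-1,4a,6-trimethyl-1,2,3,4,4a,7,8,8a-octahydronaphthalene-1-carboxylate
Conditions: Ac2O, pyridine, 4-(dimethylamino)pyridine (cat.), CH2Cl2, rt
Reagents that add atoms: acetic anhydride, CC(=O)OC(C)=O
Why: Nucleophile-catalysed acylation of the primary allylic alcohol under non-ionising basic conditions keeps the E alkene and the tetrasubstituted alkene in place.

## Compound list

1 | (R)-(−)-carvone, (5R)-2-methyl-5-(prop-1-en-2-yl)cyclohex-2-en-1-one | C=C(C)[C@@H]1CC=C(C)C(=O)C1 | starting material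
2 | iodomethane | CI | starting material
3 | lithium dienolate of carvone | C=C(C)[C@@H]1CC=C(C)C(O[Li])=C1 | intermediate
4 | (5R)-2,6-dimethyl-5-(prop-1-en-2-yl)cyclohex-2-en-1-one (both C6 epimers) | C=C(C)[C@@H]1CC=C(C)C(=O)C1C | intermediate
5 | allyl bromide (3-bromoprop-1-ene) | C=CCBr | starting material
6 | lithium dienolate of 6-methylcarvone | C=C(C)[C@@H]1CC=C(C)C(O[Li])=C1C | intermediate
7 | (5S,6S)-2,6-dimethyl-5-(prop-1-en-2-yl)-6-(prop-2-en-1-yl)cyclohex-2-en-1-one | C=C(C)[C@@H]1CC=C(C)C(=O)[C@@]1(C)CC=C | intermediate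
8 | (5R,6S)-5-(3-chloroprop-1-en-2-yl)-2,6-dimethyl-6-(prop-2-en-1-yl)cyclohex-2-en-1-one | C=C(CCl)[C@@H]1CC=C(C)C(=O)[C@@]1(C)CC=C | intermediate
9 | B-alkyldicyclohexylborane from 8 | C=C(CCl)[C@@H]1CC=C(C)C(=O)[C@@]1(C)CCCB(C2CCCCC2)C2CCCCC2 | intermediate
10 | (5R,6S)-5-(3-chloroprop-1-en-2-yl)-6-(3-hydroxypropyl)-2,6-dimethylcyclohex-2-en-1-one | C=C(CCl)[C@@H]1CC=C(C)C(=O)[C@@]1(C)CCCO | intermediate
11 | 2-[(1S,2S)-2-(3-hydroxypropyl)-2,4-dimethyl-3-oxocyclohex-4-en-1-yl]prop-2-enal | O=CC(=C)[C@@H]1CC=C(C)C(=O)[C@@]1(C)CCCO | intermediate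
12 | 2-[(1R,2S)-2-(3-hydroxypropyl)-2,4-dimethyl-3-oxocyclohex-4-en-1-yl]prop-2-enoic acid | OC(=O)C(=C)[C@@H]1CC=C(C)C(=O)[C@@]1(C)CCCO | intermediate
13 | methyl 2-[(1R,2S)-2-(3-hydroxypropyl)-2,4-dimethyl-3-oxocyclohex-4-en-1-yl]prop-2-enoate | COC(=O)C(=C)[C@@H]1CC=C(C)C(=O)[C@@]1(C)CCCO | intermediate
14 | 3-[(1S,6R)-6-(3-methoxy-3-oxoprop-1-en-2-yl)-1,3-dimethyl-2-oxocyclohex-3-en-1-yl]propanoic acid | COC(=O)C(=C)[C@@H]1CC=C(C)C(=O)[C@@]1(C)CCC(=O)O | intermediate
15 | methyl (1R,4aS,8aS)-4a,6-dimethyl-5-oxo-1,2,3,4,4a,5,8,8a-octahydronaphthalene-1-carboxylate | COC(=O)[C@@H]1CCC[C@]2(C)C(=O)C(C)=CC[C@@H]12 | intermediate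
16 | lithium C8–C9 enolate of the C9 ketone | COC(=O)[C@@H]1CCC[C@]2(C)C(O[Li])=C(C)CC[C@@H]12 | intermediate
17 | methyl (1R,4aS,8aS)-4a,6-dimethyl-5-{[(trifluoromethyl)sulfonyl]oxy}-1,2,3,4,4a,7,8,8a-octahydronaphthalene-1-carboxylate | COC(=O)[C@@H]1CCC[C@]2(C)C(OS(=O)(=O)C(F)(F)F)=C(C)CC[C@@H]12 | intermediate
18 | but-3-yn-1-ol | C#CCCO | starting material
19 | tert-butyl(but-3-yn-1-yloxy)dimethylsilane | C#CCCO[Si](C)(C)C(C)(C)C | intermediate
20 | (E)-alkenyldimethylalane | C[Al](C)/C=C(\C)CCO[Si](C)(C)C(C)(C)C | intermediate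
21 | lithium (E)-alkenyl(butyl)dimethylaluminate | [Li+].CCCC[Al-](C)(C)/C=C(\C)CCO[Si](C)(C)C(C)(C)C | intermediate
22 | (2E)-5-{[tert-butyl(dimethyl)silyl]oxy}-3-methylpent-2-en-1-ol | CC(C)(C)[Si](C)(C)OCC/C(C)=C/CO | intermediate
23 | tert-butyl{[(2E)-5-{[tert-butyl(dimethyl)silyl]oxy}-3-methylpent-2-en-1-yl]oxy}diphenylsilane | CC(C)(C)[Si](C)(C)OCC/C(C)=C/CO[Si](c1ccccc1)(c1ccccc1)C(C)(C)C | intermediate
24 | (3E)-5-{[tert-butyl(diphenyl)silyl]oxy}-3-methylpent-3-en-1-ol | OCC/C(C)=C/CO[Si](c1ccccc1)(c1ccccc1)C(C)(C)C | intermediate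
25 | tert-butyl{[(2E)-5-iodo-3-methylpent-2-en-1-yl]oxy}diphenylsilane | ICC/C(C)=C/CO[Si](c1ccccc1)(c1ccccc1)C(C)(C)C | intermediate
26 | homoallylic zinc iodide from 25 | I[Zn]CC/C(C)=C/CO[Si](c1ccccc1)(c1ccccc1)C(C)(C)C | intermediate
27 | methyl (1R,4aS,8aS)-5-[(3E)-5-{[tert-butyl(diphenyl)silyl]oxy}-3-methylpent-3-en-1-yl]-4a,6-dimethyl-1,2,3,4,4a,7,8,8a-octahydronaphthalene-1-carboxylate | COC(=O)[C@@H]1CCC[C@]2(C)C(CC/C(C)=C/CO[Si](c3ccccc3)(c3ccccc3)C(C)(C)C)=C(C)CC[C@@H]12 | intermediate
28 | lithium ester enolate of 27 | COC(O[Li])=C1CCC[C@]2(C)C(CC/C(C)=C/CO[Si](c3ccccc3)(c3ccccc3)C(C)(C)C)=C(C)CC[C@@H]12 | intermediate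
29 | methyl (1S,4aS,8aR)-5-[(3E)-5-{[tert-butyl(diphenyl)silyl]oxy}-3-methylpent-3-en-1-yl]-1,4a,6-trimethyl-1,2,3,4,4a,7,8,8a-octahydronaphthalene-1-carboxylate | COC(=O)[C@@]1(C)CCC[C@]2(C)C(CC/C(C)=C/CO[Si](c3ccccc3)(c3ccccc3)C(C)(C)C)=C(C)CC[C@@H]12 | intermediate
30 | methyl (1S,4aS,8aR)-5-[(3E)-5-hydroxy-3-methylpent-3-en-1-yl]-1,4a,6-trimethyl-1,2,3,4,4a,7,8,8a-octahydronaphthalene-1-carboxylate | COC(=O)[C@@]1(C)CCC[C@]2(C)C(CC/C(C)=C/CO)=C(C)CC[C@@H]12 | intermediate
31 | methyl (1S,4aS,8aR)-5-[(3E)-5-(acetyloxy)-3-methylpent-3-en-1-yl]-1,4a,6-trimethyl-1,2,3,4,4a,7,8,8a-octahydronaphthalene-1-carboxylate | COC(=O)[C@@]1(C)CCC[C@]2(C)C(CC/C(C)=C/COC(C)=O)=C(C)CC[C@@H]12 | target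

## Step count and least certain steps

Total: 19 steps. Longest linear sequence: 14 steps from 1 (steps 1–10 and 16–19); the side chain takes steps 11–15.

**Step 9 (key step).** The most likely failure is slow single-electron oxidation of the unactivated primary carboxylate, so that back electron transfer and hydrogen abstraction by the radical outrun cyclisation. Energy transfer from the excited iridium complex to the enone or acrylate could also lead to [2+2] cycloaddition, and some capture of the radical by the ring enone is possible. Fallback: from 14, esterification with N-hydroxyphthalimide and N,N′-diisopropylcarbodiimide should give the redox-active ester 1,3-dioxoisoindolin-2-yl 3-[(1S,6R)-6-(3-methoxy-3-oxoprop-1-en-2-yl)-1,3-dimethyl-2-oxocyclohex-3-en-1-yl]propanoate F1. Irradiating F1 with Ru(bpy)3(PF6)2, diethyl 2,6-dimethyl-1,4-dihydropyridine-3,5-dicarboxylate and i-Pr2NEt generates the same C2 radical by reductive fragmentation and ends the sequence by hydrogen atom transfer. The sensitiser has a lower triplet energy and no carboxylate oxidation is needed. The route is rejoined at 15.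

**Step 16.** Oxidative addition and transmetalation at the tetrasubstituted triflate next to quaternary C10 may be slow. Protonation of the zinc reagent, reduction of the triflate and β-hydride elimination would then compete. Fallback: from 17, Stille coupling with tributyl(vinyl)stannane (Pd(PPh3)4, LiCl, THF) should give methyl (1R,4aS,8aS)-5-ethenyl-4a,6-dimethyl-1,2,3,4,4a,7,8,8a-octahydronaphthalene-1-carboxylate F2, since the small vinyl group tolerates the hindrance. Hydroboration of the vinyl terminus with 9-borabicyclo[3.3.1]nonane gives the B-alkylborane F3. But-2-yn-1-ol is silylated to tert-butyl(but-2-yn-1-yloxy)diphenylsilane F4, and hydrozirconation with Cp2Zr(H)Cl followed by iodine gives tert-butyl{[(2E)-3-iodobut-2-en-1-yl]oxy}diphenylsilane F5. Suzuki–Miyaura coupling of F3 with F5 (PdCl2(dppf), Cs2CO3, DMF/THF/H2O) forms the unhindered C12–C13 bond and rejoins the route at 27.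

**Step 4.** The dialkylborane may reduce the C9 carbonyl or add to the second alkene, and the oxidative work-up may epoxidise the enone, because all three processes are only kinetically disfavoured. Fallback without boron: from 8, the N-oxide oxidation of step 5 gives 2-[(1S,2S)-2,4-dimethyl-3-oxo-2-(prop-2-en-1-yl)cyclohex-4-en-1-yl]prop-2-enal F6. Pinnick oxidation gives 2-[(1R,2S)-2,4-dimethyl-3-oxo-2-(prop-2-en-1-yl)cyclohex-4-en-1-yl]prop-2-enoic acid F7, and MeI/KHCO3 gives methyl 2-[(1R,2S)-2,4-dimethyl-3-oxo-2-(prop-2-en-1-yl)cyclohex-4-en-1-yl]prop-2-enoate F8. An aldehyde-selective Wacker oxidation of the allyl group (PdCl2(PhCN)2, CuCl2, AgNO2, O2, t-BuOH/MeNO2) gives methyl 2-[(1R,2S)-2,4-dimethyl-3-oxo-2-(3-oxopropyl)cyclohex-4-en-1-yl]prop-2-enoate F9. A second Pinnick oxidation rejoins the route at 14.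

**Step 5.** Displacement of the chloride may be slow, and the 2-substituted acrolein may oligomerise or dimerise under the amine released. Fallback: from 10, displacement with CsOAc in DMF gives 2-[(1S,2S)-2-(3-hydroxypropyl)-2,4-dimethyl-3-oxocyclohex-4-en-1-yl]prop-2-en-1-yl acetate F10. Methanolysis (K2CO3, MeOH) gives (5S,6S)-5-(3-hydroxyprop-1-en-2-yl)-6-(3-hydroxypropyl)-2,6-dimethylcyclohex-2-en-1-one F11. MnO2 in CH2Cl2 then oxidises only the allylic alcohol under neutral, amine-free conditions and rejoins the route at 11.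

**Step 10.** Some 1,2-reduction may compete, or O-sulfonylation of the hindered boron-bound enolate may be incomplete, returning saturated ketone. Fallback: from 15, hydrogenation (H2, Pd/C, EtOAc) gives methyl (1R,4aS,8aS)-4a,6-dimethyl-5-oxodecahydronaphthalene-1-carboxylate F12 as C6 epimers. Tf2O with 2,6-di-tert-butyl-4-methylpyridine in CH2Cl2 then gives the enol triflate by the only possible enolisation, toward C8, and rejoins the route at 17.

## Further compounds

F1 | step 9 | 1,3-dioxoisoindolin-2-yl 3-[(1S,6R)-6-(3-methoxy-3-oxoprop-1-en-2-yl)-1,3-dimethyl-2-oxocyclohex-3-en-1-yl]propanoate | COC(=O)C(=C)[C@@H]1CC=C(C)C(=O)[C@@]1(C)CCC(=O)ON2C(=O)c3ccccc3C2=O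
F2 | step 16 | methyl (1R,4aS,8aS)-5-ethenyl-4a,6-dimethyl-1,2,3,4,4a,7,8,8a-octahydronaphthalene-1-carboxylate | COC(=O)[C@@H]1CCC[C@]2(C)C(C=C)=C(C)CC[C@@H]12
F3 | step 16 | methyl (1R,4aS,8aS)-5-[2-(9-borabicyclo[3.3.1]nonan-9-yl)ethyl]-4a,6-dimethyl-1,2,3,4,4a,7,8,8a-octahydronaphthalene-1-carboxylate | COC(=O)[C@@H]1CCC[C@]2(C)C(CCB3C4CCCC3CCC4)=C(C)CC[C@@H]12
F4 | step 16 | tert-butyl(but-2-yn-1-yloxy)diphenylsilane | CC#CCO[Si](c1ccccc1)(c1ccccc1)C(C)(C)C
F5 | step 16 | tert-butyl{[(2E)-3-iodobut-2-en-1-yl]oxy}diphenylsilane | C/C(I)=C\CO[Si](c1ccccc1)(c1ccccc1)C(C)(C)C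
F6 | step 4 | 2-[(1S,2S)-2,4-dimethyl-3-oxo-2-(prop-2-en-1-yl)cyclohex-4-en-1-yl]prop-2-enal | O=CC(=C)[C@@H]1CC=C(C)C(=O)[C@@]1(C)CC=C
F7 | step 4 | 2-[(1R,2S)-2,4-dimethyl-3-oxo-2-(prop-2-en-1-yl)cyclohex-4-en-1-yl]prop-2-enoic acid | OC(=O)C(=C)[C@@H]1CC=C(C)C(=O)[C@@]1(C)CC=C
F8 | step 4 | methyl 2-[(1R,2S)-2,4-dimethyl-3-oxo-2-(prop-2-en-1-yl)cyclohex-4-en-1-yl]prop-2-enoate | COC(=O)C(=C)[C@@H]1CC=C(C)C(=O)[C@@]1(C)CC=C
F9 | step 4 | methyl 2-[(1R,2S)-2,4-dimethyl-3-oxo-2-(3-oxopropyl)cyclohex-4-en-1-yl]prop-2-enoate | COC(=O)C(=C)[C@@H]1CC=C(C)C(=O)[C@@]1(C)CCC=O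
F10 | step 5 | 2-[(1S,2S)-2-(3-hydroxypropyl)-2,4-dimethyl-3-oxocyclohex-4-en-1-yl]prop-2-en-1-yl acetate | CC(=O)OCC(=C)[C@@H]1CC=C(C)C(=O)[C@@]1(C)CCCO
F11 | step 5 | (5S,6S)-5-(3-hydroxyprop-1-en-2-yl)-6-(3-hydroxypropyl)-2,6-dimethylcyclohex-2-en-1-one | OCC(=C)[C@@H]1CC=C(C)C(=O)[C@@]1(C)CCCO
F12 | step 10 | methyl (1R,4aS,8aS)-4a,6-dimethyl-5-oxodecahydronaphthalene-1-carboxylate (C6 epimers) | COC(=O)[C@@H]1CCC[C@]2(C)C(=O)C(C)CC[C@@H]12
A1 | alternative 1 | methyl (4aS,8aR)-5-[(3E)-5-{[tert-butyl(dimethyl)silyl]oxy}-3-methylpent-3-en-1-yl]-4a,6-dimethyl-3,4,4a,7,8,8a-hexahydronaphthalene-1-carboxylate | COC(=O)C1=CCC[C@]2(C)C(CC/C(C)=C/CO[Si](C)(C)C(C)(C)C)=C(C)CC[C@@H]12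
A2 | alternative 1 | methyl (2Z,6Z,10E)-12-{[tert-butyl(dimethyl)silyl]oxy}-2-ethenyl-6,10-dimethyl-7-(prop-1-en-2-yl)dodeca-2,6,10-trienoate | COC(=O)/C(C=C)=C\CC/C(C)=C(/CC/C(C)=C/CO[Si](C)(C)C(C)(C)C)C(C)=C
A3 | alternative 2 | methyl (4aS,8aR)-5-ethenyl-4a,6-dimethyl-3,4,4a,7,8,8a-hexahydronaphthalene-1-carboxylate | COC(=O)C1=CCC[C@]2(C)C(C=C)=C(C)CC[C@@H]12
A4 | alternative 2 | methyl (5S,6R)-5-ethynyl-5-methyl-6-(3-methylbut-3-en-1-yl)cyclohex-1-ene-1-carboxylate | COC(=O)C1=CCC[C@](C)(C#C)[C@H]1CCC(C)=C
A5 | alternative 3 | methyl (1R,4aS,8aS)-4a,6-dimethyl-5,8-dioxo-1,4,4a,5,8,8a-hexahydronaphthalene-1-carboxylate | COC(=O)[C@@H]1C=CC[C@]2(C)C(=O)C(C)=CC(=O)[C@@H]12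
A6 | alternative 3 | 2,6-dimethyl-1,4-benzoquinone | CC1=CC(=O)C=C(C)C1=O
A7 | alternative 3 | methyl (2E)-penta-2,4-dienoate | C=C/C=C/C(=O)OC
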